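Amber's split odds read 0.610, and I work from that number. By split odds I mean product at 5.9 min over starting material charged and not in product. You asked for a quick number on red, and your hunch is that red scales with its coupling partner. That is order 1, the zero of my scale: doubling [coupling partner] doubles the odds.

| flask | starting material | coupling partner | catalyst | product | time |
|---|---|---|---|---|---|
| amber | 80.0 mM | 200 mM | 2.40 mM |  |  |
| blue | 32.0 mM | 152 mM | 2.40 mM |  |  |
| teal | 80.0 mM | 200 mM | 2.40 mM | 24.0 mM |  |
| violet | 80.0 mM | 100 mM | 2.40 mM |  |  |
| red | 80.0 mM | 31.0 mM | 2.40 mM |  | 5.9 min |

| amber run: time / min | amber run: [product] / mM | blue run: time / min | blue run: [product] / mM | teal run: time / min | teal run: [product] / mM | violet run: time / min | violet run: [product] / mM |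
|---|---|---|---|---|---|---|---|
| 0.24 | 5.0 | 0.24 | 0.2 | 0.24 | 26.5 | 0.24 | 3.4 |
| 0.53 | 9.6 | 0.53 | 3.5 | 0.53 | 32.7 | 0.53 | 7.3 |
| 1.2 | 17.1 | 1.2 | 6.9 | 1.2 | 40.5 | 1.2 | 12.3 |
| 2.6 | 25.6 | 2.6 | 9.3 | 2.6 | 51.0 | 2.6 | 18.1 |
| 5.9 | 30.3 | 5.9 | 9.4 | 5.9 | 54.4 | 5.9 | 22.0 |

(each reading ± 1 mM)

* reaction order in [coupling partner] at the outset, round the charge of the amber run, defined at two percent of the starting material turned into product
* reaction order in [starting material] at the outset, round the charge of the amber run, defined at two percent of the starting material turned into product (one fixed amount of product, the same in the runs compared)
* product in the red run at 5.9 min, as a share of the starting material charged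

- Overall: starting material + coupling partner -> product, with catalyst as catalyst.
- Constant volume, constant temperature.
- A reading of a species includes what of it is bound.
- An order is taken over about fifteen percent of the charge, up and down.

I read the stall in these runs as a side loss of starting material, first order in it like the coupling. On that reading [starting material] cancels from the odds, I commit to order 1 in it, and I take the order of the odds in [coupling partner] as the order of the outset rate. Teal's gain over its added product, 30.4 mM, matches amber's reading of 30.3 mM within the scatter, so I take it that added product leaves the split as it is in teal.

Violet reads odds of 0.379. Amber has twice violet's charge of coupling partner, yet its odds read 1.61 times violet's, not 2 times. That reads as an order of 0.685, with the scatter of the readings on it.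

Blue tests this, since it was not used and has a different [starting material]. The rule gives blue odds of 0.505, so 10.7 mM of product against a reading of 9.4 mM, with a scatter of 1 mM.

For red the rule gives odds of 0.170, a share of 14.5%. Your order 1 gives 8.63%, which is less than mine. In red the coupling partner is the limiting reagent, capping the share at 38.8%, and my figure stays under that.

The forecast holds that “every run stalls early with plenty of reagent left”, and it gives 0.4 in [coupling partner], 0.7 in [starting material] and 11.5% for red, each lower than mine.

The simulation gives 0.62 in [coupling partner], 1.1 in [starting material] and 14.0% for red at 5.9 min.

    catalyst + starting material + coupling partner → product + catalyst (1680 L² mol⁻² min⁻¹)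
    starting material → decomposed substrate (0.3642 min⁻¹)
    2 coupling partner ⇌ idle reagent dimer, settled at all times (16.50 L mol⁻¹)

Red's odds come to 0.163, a quarter of amber's 0.610, against my 0.170. Red's share is held down by the conversion of starting material into decomposed substrate: the red run without that conversion gives 26.2%, not 14.0%. The odds of that run are twice those of the red run as it is, at 0.355.

The numbers in the tables are calculated with made-up constants; the scatter is artificial.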